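# Total synthesis of Volvaltrate B

**Numbering used below.** Iridoid numbering: C1 acylal, O2, C3=C4 enol ether, C5 tertiary carbinol, C6 CH2, C7 CH–OAc, C8 quaternary carbinol, C9 ring-fusion CH, C10 CH2Cl, C11 CH2O–acyl.

## Retrosynthetic overview
1. Target ⇐ C7 acetylation ⇐ C11 esterification of diol **24** with acid **27**. Acid **27** comes from 3-methyl-2-oxobutanoate by enzymatic reduction and isovalerylation.
2. The C8 chlorohydrin ⇐ HCl opening of a spiro-epoxide ⇐ Corey–Chaykovsky methylenation of the C8 ketone of the cis-fused cyclopenta[c]pyran acylal.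
3. The C1 acylal and C3=C4 enol ether ⇐ lactol ⇐ DIBAL reduction of an enol lactone ⇐ a δ-acetal carboxylic acid.
4. Cyclopentane ring (present from step 1, from cyclopentadiene + ¹O2):
   - C7: enzymatic desymmetrisation of the meso diol diacetate.
   - C5: 1,2-addition to a 2-iodoenone, anti to the C7 silyl ether.
   - C8/C9: Weitz–Scheffer epoxidation of an enal, then Red-Al opening.
   - Ring order: cyclopentane ring (step 1), pyranone ring (step 16), oxirane (step 20, opened in step 21).

Assumptions:
- 2-Bromo-3,3-diethoxypropene (**10**) is taken as commercially available.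
- The esterase gives the (1R,4S) monoacetate.
- The pseudo-axial (natural) 1-OIval anomer is the major acylal.

## Route

**Step 1**
Reactants: **1** cyclopenta-1,3-diene
Product: **2** 2,3-dioxabicyclo[2.2.1]hept-5-ene (achiral endoperoxide)
Conditions: ³O₂, hν, Rose Bengal, MeOH, −20 °C
Reagents that add atoms: dioxygen, O=O
Why: Singlet-oxygen [4+2] photo-oxygenation bridges C1/C4 of the diene with a cis peroxide.

**Step 2**
Reactants: **2**
Product: **3** cis-cyclopent-4-ene-1,3-diol (meso)
Conditions: thiourea, MeOH, 0 °C → rt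
Reagents that add atoms: none
Why: Thiourea reductively cleaves the O–O bond (Kaneko reduction), keeping the cis-1,3-diol.

**Step 3**
Reactants: **3**
Product: **4** cis-3,5-diacetoxycyclopent-1-ene (meso)
Conditions: Ac₂O, pyridine, DMAP (cat.), CH₂Cl₂, 0 °C → rt
Reagents that add atoms: acetic anhydride, CC(=O)OC(C)=O
Why: Plain O-acetylation of both hydroxyls.

**Step 4**
Reactants: **4**
Product: **5** (1R,4S)-4-hydroxycyclopent-2-en-1-yl acetate, the first stereocentre (becomes C7)
Conditions: electric-eel acetylcholinesterase (serine hydrolase, EC 3.1.1.7), 0.1 M phosphate pH 7.0, rt, pH-stat with NaOH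
Reagents that add atoms: water, O
Why: Enantiotopic-group-selective enzymatic hydrolysis (desymmetrisation) removes one acetate and gives the monoacetate in ≥98% ee.

**Step 5**
Reactants: **5**
Product: **6** the C7 TBS ether of **5**, OAc retained (cis-1,4)
Conditions: TBSCl, imidazole, DMF, 0 °C (use immediately to avoid acyl migration)
Reagents that add atoms: TBSCl, CC(C)(C)[Si](C)(C)Cl
Why: Silylation protects the free hydroxyl, which will become C7–O.

**Step 6**
Reactants: **6**
Product: **7** (1R,4S)-4-(TBSO)cyclopent-2-en-1-ol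
Conditions: K₂CO₃, MeOH, 0 °C
Reagents that add atoms: none
Why: Methanolysis of the acetate only; the silyl ether is untouched.

**Step 7**
Reactants: **7**
Product: **8** (S)-4-(TBSO)cyclopent-2-en-1-one (C5 = carbonyl)
Conditions: Dess–Martin periodinane, NaHCO₃, CH₂Cl₂, 0 °C → rt
Reagents that add atoms: none
Why: Buffered oxidation of the allylic alcohol to the enone leaves the γ-silyloxy centre intact.

**Step 8**
Reactants: **8**
Product: **9** (S)-4-(TBSO)-2-iodocyclopent-2-en-1-one (iodine on C9)
Conditions: I₂, pyridine, CH₂Cl₂, 0 °C → rt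
Reagents that add atoms: iodine, II
Why: Johnson α-iodination (conjugate addition of pyridine, iodination, elimination).

**Step 9**
Reactants: **9**, **10** 2-bromo-3,3-diethoxyprop-1-ene
Product: **11** tertiary allylic alcohol; C5–OH cis to C7–OTBS, C4 unit = C(=CH₂)CH(OEt)₂ on the opposite face, C9–I retained
Conditions: **10**, t-BuLi, THF, −78 °C; then anhydrous CeCl₃; then **9**, −78 °C
Reagents that add atoms: none
Why: The organocerium adds 1,2 (cerium suppresses enolisation and Li–I exchange) anti to the C7 silyloxy group, so C5 is set with OH cis to OTBS (C5–OH and C7–OTBS both "up", C4 "down").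

**Step 10**
Reactants: **11**
Product: **12** primary alcohol C11–OH; C4 now CH (C4 epimeric mixture, irrelevant later)
Conditions: 9-BBN (2.5 equiv), THF, 0 °C → rt; then NaOH, H₂O₂, 0 °C
Reagents that add atoms: hydrogen peroxide, OO
Why: Hydroboration–oxidation of the 1,1-disubstituted alkene puts OH on the terminal CH₂ (C11), while the hindered vinyl iodide is untouched.

**Step 11**
Reactants: **12**
Product: **13** C11–OTBS ether
Conditions: TBSCl, imidazole, DMF, rt
Reagents that add atoms: TBSCl, CC(C)(C)[Si](C)(C)Cl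
Why: Selective silylation of the primary hydroxyl; the tertiary C5–OH is unreactive.

**Step 12**
Reactants: **13**
Product: **14** enal (C9–CHO = C1)
Conditions: t-BuLi (3 equiv), THF, −78 °C; then DMF
Reagents that add atoms: DMF, CN(C)C=O
Why: Li–I exchange on the vinyl iodide (one equivalent is consumed by the OH) and formylation of the vinyllithium with DMF.

**Step 13**
Reactants: **14**
Product: **15** α,β-epoxy aldehyde; epoxide O on the face opposite C5–OH and C7–OTBS, i.e. on the C4 side ("down")
Conditions: 30% H₂O₂, NaOH (aq, cat.), MeOH, 0 °C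
Reagents that add atoms: hydrogen peroxide, OO
Why: Weitz–Scheffer nucleophilic epoxidation: HOO⁻ adds to C8 anti to the C7 silyloxy group, and the alkene C4=C11 is inert to nucleophilic epoxidation.

**Step 14**
Reactants: **15**
Product: **16** C1 primary alcohol (down), C8 secondary alcohol (O down, trans to C7–OTBS), H9 up
Conditions: Red-Al (4 equiv), THF/toluene, 0 °C → rt
Reagents that add atoms: none
Why: Red-Al reduces the aldehyde, then opens the 2,3-epoxy alkoxide at C9 by intramolecular hydride delivery from the top face with inversion, giving H9 up, C1 down and retaining C8–O.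

**Step 15**
Reactants: **16**
Product: **17** C1 carboxylic acid; acetal, OTBS and C8–OH intact
Conditions: TEMPO (0.1 equiv), NaClO₂, NaOCl (cat.), MeCN/pH 6.7 phosphate buffer, 35 °C
Reagents that add atoms: sodium chlorite, [Na+].[O-]Cl=O
Why: Zhao–Grabowski TEMPO oxidation is selective for the primary alcohol over the hindered secondary and tertiary alcohols, and the buffer protects the acetal.

**Step 16**
Reactants: **17**
Product: **18** cis-fused enol lactone (C1=O, O2, C3=C4); C4 stereochemistry lost
Conditions: PPTS (0.2 equiv), toluene, 80 °C, 4 Å MS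
Reagents that add atoms: none
Why: The acetal ionises, the carboxylate closes the six-membered ring (cis to C4, fixing cis ring fusion), and loss of EtOH (E1) gives the trisubstituted enol lactone; this merges the C4 epimers.

**Step 17**
Reactants: **18**
Product: **19** lactol (C1–OH, anomers unresolved) with enol ether C3=C4
Conditions: DIBAL-H (4 equiv), CH₂Cl₂, −78 °C; MeOH quench, Rochelle salt
Reagents that add atoms: none
Why: Partial reduction of the lactone carbonyl to the hemiacetal; the extra equivalents are consumed by the two free OH groups.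

**Step 18**
Reactants: **19**
Product: **20** C1 isovalerate acylal (natural anomer, OIval cis to H9)
Conditions: (iPrCH₂CO)₂O (1.1 equiv), DMAP (0.1 equiv), pyridine, CH₂Cl₂, −20 → 0 °C
Reagents that add atoms: isovaleric anhydride, CC(C)CC(=O)OC(=O)CC(C)C
Why: Chemoselective acylation of the more acidic, less hindered anomeric OH; the anomeric effect favours the pseudo-axial acylal, and the minor anomer is chromatographed off.

**Step 19**
Reactants: **20**
Product: **21** C8 ketone (C8 stereocentre intentionally destroyed)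
Conditions: Dess–Martin periodinane, NaHCO₃, CH₂Cl₂, rt
Reagents that add atoms: none
Why: Buffered oxidation of the secondary alcohol; the tertiary C5–OH, the acylal and the enol ether are untouched.

**Step 20**
Reactants: **21**
Product: **22** spiro-epoxide at C8 (CH₂ on the convex top face, O down, trans to C7–OTBS)
Conditions: Me₃S⁺ I⁻ (3 equiv), n-BuLi (3 equiv), THF, −10 → 0 °C
Reagents that add atoms: trimethylsulfonium iodide, C[S+](C)C.[I-]
Why: Corey–Chaykovsky methylenation with dimethylsulfonium methylide; the ylide carbon attacks the convex face of the cis-fused bicycle, so the epoxide oxygen ends up on the concave face.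

**Step 21**
Reactants: **22**
Product: **23** C8 tertiary alcohol with C10–Cl (bis-TBS)
Conditions: 1 M HCl in Et₂O (1.5 equiv), CH₂Cl₂, −78 → −40 °C
Reagents that add atoms: hydrogen chloride, Cl
Why: Acid-assisted SN2 opening of the spiro-epoxide by chloride at the unhindered CH₂ (C10), with retention at C8.

**Step 22**
Reactants: **23**
Product: **24** diol (C7–OH, C11–OH)
Conditions: HF·pyridine, pyridine, THF, 0 °C → rt
Reagents that add atoms: none
Why: The buffered, acidic fluoride removes both silyl ethers without base, which could re-close the chlorohydrin to the epoxide.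

**Side-chain branch**

**Step 23**
Reactants: **25** sodium 3-methyl-2-oxobutanoate
Product: **26** (R)-2-hydroxy-3-methylbutanoic acid
Conditions: a 2-hydroxyisocaproate dehydrogenase (NAD⁺-dependent oxidoreductase, EC 1.1.1.-) picked from a panel to give (R)-**26**, NAD⁺ (cat.), glucose, glucose dehydrogenase, pH 7 phosphate buffer, 30 °C
Reagents that add atoms: none
Why: Enzymatic asymmetric carbonyl reduction (hydride from NADH, recycled with glucose) gives the (R)-α-hydroxy acid.

**Step 24**
Reactants: **26**
Product: **27** (R)-2-(isovaleryloxy)-3-methylbutanoic acid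
Conditions: isovaleryl chloride (2.5 equiv), pyridine, CH₂Cl₂, 0 °C; then THF/H₂O, rt
Reagents that add atoms: isovaleryl chloride, CC(C)CC(=O)Cl
Why: Acylation of both OH and CO₂H, then hydrolysis of the mixed anhydride returns the carboxylic acid and leaves the α-isovalerate ester.

**Step 25**
Reactants: **24**, **27**
Product: **28** C11 ester of **24** with acid **27**
Conditions: EDC·HCl (1.3 equiv), DMAP (0.2 equiv), CH₂Cl₂, 0 °C → rt
Reagents that add atoms: none
Why: Steglich esterification is selective for the unhindered primary C11–OH over the secondary C7–OH and the tertiary alcohols.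

**Step 26**
Reactants: **28**
Product: **29** Volvaltrate B
Conditions: Ac₂O (5 equiv), pyridine, DMAP (0.1 equiv), CH₂Cl₂, 0 °C → rt
Reagents that add atoms: acetic anhydride, CC(=O)OC(C)=O
Why: Acetylation of the remaining secondary C7–OH; the two tertiary alcohols (C5, C8) are too hindered to react.

## Compound list
1 | cyclopenta-1,3-diene | C1C=CC=C1 | starting material
2 | 2,3-dioxabicyclo[2.2.1]hept-5-ene | C1=CC2CC1OO2 | intermediate
3 | cis-cyclopent-4-ene-1,3-diol | O[C@H]1C[C@@H](O)C=C1 | intermediate
4 | cis-3,5-diacetoxycyclopentene | CC(=O)O[C@H]1C[C@@H](OC(C)=O)C=C1 | intermediate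
5 | (1R,4S)-4-hydroxycyclopent-2-en-1-yl acetate | O[C@H]1C[C@@H](OC(C)=O)C=C1 | intermediate
6 | (1R,4S)-4-(TBSO)cyclopent-2-en-1-yl acetate | CC(C)(C)[Si](C)(C)O[C@H]1C[C@@H](OC(C)=O)C=C1 | intermediate
7 | (1R,4S)-4-(TBSO)cyclopent-2-en-1-ol | CC(C)(C)[Si](C)(C)O[C@H]1C[C@@H](O)C=C1 | intermediate
8 | (S)-4-(TBSO)cyclopent-2-en-1-one | CC(C)(C)[Si](C)(C)O[C@H]1CC(=O)C=C1 | intermediate
9 | (S)-4-(TBSO)-2-iodocyclopent-2-en-1-one | CC(C)(C)[Si](C)(C)O[C@H]1CC(=O)C(I)=C1 | intermediate
10 | 2-bromo-3,3-diethoxyprop-1-ene | C=C(Br)C(OCC)OCC | starting material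
11 | 1-[1-(diethoxymethyl)vinyl]-2-iodo-4-(TBSO)cyclopent-2-en-1-ol, OH cis to OTBS | C=C(C(OCC)OCC)[C@@]1(O)C[C@H](O[Si](C)(C)C(C)(C)C)C=C1I | intermediate
12 | C11 primary alcohol (C4 epimeric mixture) | OCC(C(OCC)OCC)[C@@]1(O)C[C@H](O[Si](C)(C)C(C)(C)C)C=C1I | intermediate
13 | C11-OTBS ether | CC(C)(C)[Si](C)(C)OCC(C(OCC)OCC)[C@@]1(O)C[C@H](O[Si](C)(C)C(C)(C)C)C=C1I | intermediate
14 | enal | CC(C)(C)[Si](C)(C)OCC(C(OCC)OCC)[C@@]1(O)C[C@H](O[Si](C)(C)C(C)(C)C)C=C1C=O | intermediate
15 | α,β-epoxy aldehyde (O down) | CC(C)(C)[Si](C)(C)OCC(C(OCC)OCC)[C@@]1(O)C[C@H](O[Si](C)(C)C(C)(C)C)[C@H]2O[C@@]12C=O | intermediate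
16 | C1 alcohol / C8 secondary alcohol, H9 up | CC(C)(C)[Si](C)(C)OCC(C(OCC)OCC)[C@@]1(O)C[C@H](O[Si](C)(C)C(C)(C)C)[C@@H](O)[C@H]1CO | intermediate
17 | C1 carboxylic acid | CC(C)(C)[Si](C)(C)OCC(C(OCC)OCC)[C@@]1(O)C[C@H](O[Si](C)(C)C(C)(C)C)[C@@H](O)[C@H]1C(=O)O | intermediate
18 | cis-fused enol lactone | CC(C)(C)[Si](C)(C)O[C@H]1C[C@]2(O)C(CO[Si](C)(C)C(C)(C)C)=COC(=O)[C@@H]2[C@@H]1O | intermediate
19 | lactol (C1 anomers unspecified) | CC(C)(C)[Si](C)(C)O[C@H]1C[C@]2(O)C(CO[Si](C)(C)C(C)(C)C)=COC(O)[C@@H]2[C@@H]1O | intermediate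
20 | C1 isovalerate acylal, C8–OH | CC(C)(C)[Si](C)(C)O[C@H]1C[C@]2(O)C(CO[Si](C)(C)C(C)(C)C)=CO[C@@H](OC(=O)CC(C)C)[C@@H]2[C@@H]1O | intermediate
21 | C8 ketone | CC(C)(C)[Si](C)(C)O[C@H]1C[C@]2(O)C(CO[Si](C)(C)C(C)(C)C)=CO[C@@H](OC(=O)CC(C)C)[C@@H]2C1=O | intermediate
22 | spiro-epoxide | CC(C)(C)[Si](C)(C)O[C@H]1C[C@]2(O)C(CO[Si](C)(C)C(C)(C)C)=CO[C@@H](OC(=O)CC(C)C)[C@@H]2[C@@]13CO3 | intermediate
23 | chlorohydrin, bis-TBS | CC(C)(C)[Si](C)(C)O[C@H]1C[C@]2(O)C(CO[Si](C)(C)C(C)(C)C)=CO[C@@H](OC(=O)CC(C)C)[C@@H]2[C@@]1(O)CCl | intermediate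
24 | chlorohydrin diol (C7–OH, C11–OH) | O[C@H]1C[C@]2(O)C(CO)=CO[C@@H](OC(=O)CC(C)C)[C@@H]2[C@@]1(O)CCl | intermediate
25 | sodium 3-methyl-2-oxobutanoate | CC(C)C(=O)C(=O)[O-].[Na+] | starting material
26 | (R)-2-hydroxy-3-methylbutanoic acid | OC(=O)[C@H](O)C(C)C | intermediate
27 | (R)-2-(isovaleryloxy)-3-methylbutanoic acid | OC(=O)[C@H](OC(=O)CC(C)C)C(C)C | intermediate
28 | C11 ester of diol 24 | O[C@H]1C[C@]2(O)C(COC(=O)[C@H](OC(=O)CC(C)C)C(C)C)=CO[C@@H](OC(=O)CC(C)C)[C@@H]2[C@@]1(O)CCl | intermediate
29 | Volvaltrate B | CC(=O)O[C@H]1C[C@]2(O)C(COC(=O)[C@H](OC(=O)CC(C)C)C(C)C)=CO[C@@H](OC(=O)CC(C)C)[C@@H]2[C@@]1(O)CCl | target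

## Totals
- Total steps: 26.
- Longest linear sequence: 24 steps (steps 1–22, then 25 and 26).

## Three steps most likely to fail
1. **Step 20 (C8 methylenation).** The facial selectivity is set only by the convex/concave bias of the bicycle and could be eroded by C9 epimerisation or β-acyloxy elimination. Fallback: change the order, installing C10 on the enone stage (conjugate addition of LiCH₂OPMB to **8**, then Saegusa oxidation) so that Weitz–Scheffer epoxidation sets the C8 oxygen trans to C7–OTBS, then convert CH₂OPMB to the spiro-epoxide.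
2. **Steps 17–18 (lactol/acylal, C1 configuration).** The lactol can ring-open to the dialdehyde, and the anomer ratio on acylation is uncertain. Fallback: pre-form the C1 acylal and the O2–C3 enol ether on a cyclopentanone (aldehyde + isovaleryl chloride → α-chloro ester, then O-alkylation with a (Z)-iodo aldehyde enolate) and close C4–C5 by intramolecular Nozaki–Hiyama–Kishi addition to the C5 ketone.
3. **Step 21 (HCl opening of the epoxide).** The acylal, enol ether and allylic tertiary alcohol are acid-sensitive, and attack at C8 is a regiochemical risk. Fallback: add LiCH₂Cl (ICH₂Cl/MeLi·LiBr) to the C8 ketone of a silyl-protected analogue before any acylation, giving the chlorohydrin directly with no epoxide stage.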